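**Plan**

1. Locants: ring A has C1 (bridge), C3 (O), C4 (prenyl), C5 (OMe); ring B has C1′ (bridge), C2′ (OMe), C3′ (OH), C4′ (OAc). After removal of the acetate, one O‑methyl and the phenol protection, ring A is cut at C3–C4 and C5–C6 (C2–C3 is broken and re-made in the same step) into cyclobutenone 9 and ynol ether 13.
2. Enabling feature: ring A carries oxygen, the prenyl carbon and oxygen on the adjacent carbons C3, C4 and C5, with the bridge at C1 meta to both oxygens. A vinylketene and a 1‑alkoxyalkyne assemble exactly this pattern in one operation.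
3. The four-membered ring of 9 is cut into terminal alkyne 7 and dichloroketene; 7 goes back to 2,3,4‑trihydroxybenzaldehyde by a two-carbon and a one-carbon extension; 13 is cut between the alkyne and the prenyl CH2.
4. Forward: ring B is bought; the bridge and the four-membered ring are built on it (steps 1–7); ring A is closed in step 9; O‑methylation, MOM removal and mono-acetylation finish the route.
5. Stereochemistry: the target has no stereocentre and its side-chain alkene bears two identical methyl groups, so nothing has to be controlled.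

Key step: step 9

**Route**

Step 1
Reactants: 1 2,3,4‑trihydroxybenzaldehyde
Product: 2 2‑hydroxy‑3,4‑bis(methoxymethoxy)benzaldehyde
Conditions: MOMCl (2.2 equiv), K2CO3, acetone, 0 °C → rt
Reagents that add atoms: chloromethyl methyl ether, COCCl
Why: Williamson-type O‑alkylation should stop at the C3 and C4 hydroxyls, because the C2 hydroxyl is held in a hydrogen bond to the formyl oxygen and is the least nucleophilic.

Step 2
Reactants: 2 2‑hydroxy‑3,4‑bis(methoxymethoxy)benzaldehyde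
Product: 3 2‑methoxy‑3,4‑bis(methoxymethoxy)benzaldehyde
Conditions: MeI, K2CO3, DMF, 40 °C
Reagents that add atoms: iodomethane, CI
Why: Williamson methylation in a dipolar aprotic solvent breaks the chelate and sets the ring B methoxy group while the MOM ethers are inert to base.

Step 3
Reactants: 3 2‑methoxy‑3,4‑bis(methoxymethoxy)benzaldehyde
Product: 4 ethyl (E)‑3‑[2‑methoxy‑3,4‑bis(methoxymethoxy)phenyl]prop‑2‑enoate
Conditions: Ph3P=CHCO2Et, PhMe, 90 °C
Reagents that add atoms: ethyl (triphenylphosphoranylidene)acetate, CCOC(=O)C=P(c1ccccc1)(c1ccccc1)c1ccccc1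
Why: Wittig olefination with a stabilised ylide adds the second bridge carbon and the future C1 of ring A; the alkene geometry (E expected) is irrelevant because the double bond is saturated next.

Step 4
Reactants: 4 ethyl (E)‑3‑[2‑methoxy‑3,4‑bis(methoxymethoxy)phenyl]prop‑2‑enoate
Product: 5 ethyl 3‑[2‑methoxy‑3,4‑bis(methoxymethoxy)phenyl]propanoate
Conditions: H2 (1 atm), Pd/C, EtOAc, rt
Reagents that add atoms: none
Why: Heterogeneous catalytic hydrogenation reduces only the conjugated C=C bond, since the ester and the aryl MOM ethers are inert and no benzyl-type group is present.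

Step 5
Reactants: 5 ethyl 3‑[2‑methoxy‑3,4‑bis(methoxymethoxy)phenyl]propanoate
Product: 7 1‑(but‑3‑yn‑1‑yl)‑2‑methoxy‑3,4‑bis(methoxymethoxy)benzene, via 3‑arylpropanal 6 (not isolated)
Conditions: i‑Bu2AlH, CH2Cl2, −78 °C; then MeOH, K2CO3, MeC(O)C(N2)P(O)(OMe)2, −78 °C → rt
Reagents that add atoms: dimethyl (1‑diazo‑2‑oxopropyl)phosphonate, COP(=O)(OC)C(=[N+]=[N-])C(C)=O
Why: Half-reduction of the ester at low temperature gives an aluminium hemiacetal that releases aldehyde 6 on adding methanol and base, and Seyferth–Gilbert homologation with the Ohira–Bestmann reagent converts it in the same flask into the terminal alkyne under basic conditions that spare the MOM ethers.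

Step 6
Reactants: 7 1‑(but‑3‑yn‑1‑yl)‑2‑methoxy‑3,4‑bis(methoxymethoxy)benzene
Product: 8 4,4‑dichloro‑3‑{2‑[2‑methoxy‑3,4‑bis(methoxymethoxy)phenyl]ethyl}cyclobut‑2‑en‑1‑one
Conditions: Cl3CCOCl, Zn–Cu couple, Et2O–DME, rt
Reagents that add atoms: trichloroacetyl chloride, O=C(Cl)C(Cl)(Cl)Cl
Why: [2+2] cycloaddition of dichloroketene (zinc dehalogenation of the acid chloride) to a terminal alkyne gives the 3‑substituted 4,4‑dichlorocyclobutenone regioselectively, the ketene carbonyl carbon bonding to the terminal alkyne carbon, while DME ties up ZnCl2 and so shields the acetal groups.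

Step 7
Reactants: 8 4,4‑dichloro‑3‑{2‑[2‑methoxy‑3,4‑bis(methoxymethoxy)phenyl]ethyl}cyclobut‑2‑en‑1‑one
Product: 9 3‑{2‑[2‑methoxy‑3,4‑bis(methoxymethoxy)phenyl]ethyl}cyclobut‑2‑en‑1‑one
Conditions: Zn, AcOH, TMEDA, EtOH, 0 °C → rt
Reagents that add atoms: none
Why: Reductive dechlorination of the α,α‑dichloroketone with zinc in amine-buffered acetic acid is the standard second stage of this cyclobutenone synthesis and avoids both over-reduction and acid damage to the MOM ethers.

Step 8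
Reactants: 10 chloroacetaldehyde dimethyl acetal; 11 prenyl bromide (1‑bromo‑3‑methylbut‑2‑ene)
Product: 13 1‑methoxy‑5‑methylhex‑4‑en‑1‑yne, via sodium methoxyacetylide 12 (not isolated)
Conditions: NaNH2 (3.0 equiv), NH3 (l), −33 °C; then 11, THF, −70 → −33 °C; NH4Cl
Reagents that add atoms: none
Why: Twofold elimination from the chloroacetal and deprotonation give sodium methoxyacetylide, and SN2 acetylide alkylation at the primary carbon of the allylic bromide gives the ynol ether, with exactly three equivalents of amide so that no strong base is left to isomerise the skipped enyne.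

Step 9
Reactants: 9 3‑{2‑[2‑methoxy‑3,4‑bis(methoxymethoxy)phenyl]ethyl}cyclobut‑2‑en‑1‑one; 13 1‑methoxy‑5‑methylhex‑4‑en‑1‑yne
Product: 18 3‑methoxy‑5‑{2‑[2‑methoxy‑3,4‑bis(methoxymethoxy)phenyl]ethyl}‑2‑(3‑methylbut‑2‑en‑1‑yl)phenol, via vinylketene 14 (not isolated), via 4‑vinylcyclobutenone 15 (not isolated), via dienylketene 16 (not isolated), via cyclohexa‑2,4‑dienone 17 (not isolated)
Conditions: PhMe, 80 °C, sealed tube (13, 1.5 equiv)
Reagents that add atoms: none
Why: Heat opens cyclobutenone 9 by a 4π‑electrocyclic reaction to vinylketene 14, which takes up ynol ether 13 in a [2+2] cycloaddition (new ring A bonds C3–C4 and C5–C6) to give 15; a second 4π opening to dienylketene 16, 6π‑electrocyclisation to cyclohexadienone 17 (re-making the C2–C3 bond broken in the first opening) and tautomerisation give phenol 18. The closest known reaction is the Danheiser benzannulation of 3‑alkylcyclobutenones with 1‑alkoxyalkynes, which gives 2‑substituted resorcinol monoethers. Ring A, the only ring formed, closes by thermal disrotatory 6π‑electrocyclisation of the triene made up of the ketene C=C bond and the two alkenes of 16, and aromatisation makes the cascade irreversible. No stereocentre is created, and the single stereocentre of 15 is destroyed in the following ring opening. The step needs regioselectivity in the [2+2] event, which the polarisation of the ynol ether secures: its prenyl-bearing carbon is the nucleophilic terminus and bonds to the ketene carbonyl carbon, so the prenyl group lands between the two oxygens. It also needs the ketene to choose the alkyne over the prenyl C=C bond and the product phenol, which the far higher reactivity of the electron-rich alkyne used in excess should provide, and a methyl ynol ether cannot fragment by retro-ene loss of an alkene at this temperature.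

Step 10
Reactants: 18 3‑methoxy‑5‑{2‑[2‑methoxy‑3,4‑bis(methoxymethoxy)phenyl]ethyl}‑2‑(3‑methylbut‑2‑en‑1‑yl)phenol
Product: 19 1‑{2‑[3,5‑dimethoxy‑4‑(3‑methylbut‑2‑en‑1‑yl)phenyl]ethyl}‑2‑methoxy‑3,4‑bis(methoxymethoxy)benzene
Conditions: MeI, K2CO3, acetone, reflux
Reagents that add atoms: iodomethane, CI
Why: Williamson methylation of the only free phenol completes the symmetrical 3,5‑dimethoxy‑4‑prenyl pattern of ring A and removes the ortho-prenyl phenol before any acid is used.

Step 11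
Reactants: 19 1‑{2‑[3,5‑dimethoxy‑4‑(3‑methylbut‑2‑en‑1‑yl)phenyl]ethyl}‑2‑methoxy‑3,4‑bis(methoxymethoxy)benzene
Product: 20 4‑{2‑[3,5‑dimethoxy‑4‑(3‑methylbut‑2‑en‑1‑yl)phenyl]ethyl}‑3‑methoxybenzene‑1,2‑diol
Conditions: HCl (cat.), MeOH, 40 °C
Reagents that add atoms: none
Why: Acid-catalysed acetal exchange with methanol removes both MOM ethers, and because ring A has no free hydroxyl next to the prenyl group, chroman formation is excluded and the mild acid should leave the trisubstituted alkene alone.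

Step 12
Reactants: 20 4‑{2‑[3,5‑dimethoxy‑4‑(3‑methylbut‑2‑en‑1‑yl)phenyl]ethyl}‑3‑methoxybenzene‑1,2‑diol
Product: 21 4‑{2‑[3,5‑dimethoxy‑4‑(3‑methylbut‑2‑en‑1‑yl)phenyl]ethyl}‑2‑hydroxy‑3‑methoxyphenyl acetate
Conditions: Ac2O (1.0 equiv), pyridine, CH2Cl2, −20 → 0 °C
Reagents that add atoms: acetic anhydride, CC(=O)OC(C)=O
Why: O‑Acylation with one equivalent of anhydride should go to the C4′ hydroxyl, because the C3′ hydroxyl is flanked on both sides (OMe and OH) and hydrogen-bonded to the methoxy oxygen, and any C3′ acetate can migrate to the less crowded C4′ oxygen, so kinetic and thermodynamic preferences point the same way.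

**Compound list**

1 | 2,3,4‑trihydroxybenzaldehyde | O=Cc1ccc(O)c(O)c1O | starting material
2 | 2‑hydroxy‑3,4‑bis(methoxymethoxy)benzaldehyde | O=Cc1ccc(OCOC)c(OCOC)c1O | intermediate
3 | 2‑methoxy‑3,4‑bis(methoxymethoxy)benzaldehyde | O=Cc1ccc(OCOC)c(OCOC)c1OC | intermediate
4 | ethyl (E)‑3‑[2‑methoxy‑3,4‑bis(methoxymethoxy)phenyl]prop‑2‑enoate | CCOC(=O)/C=C/c1ccc(OCOC)c(OCOC)c1OC | intermediate
5 | ethyl 3‑[2‑methoxy‑3,4‑bis(methoxymethoxy)phenyl]propanoate | CCOC(=O)CCc1ccc(OCOC)c(OCOC)c1OC | intermediate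
6 | 3‑[2‑methoxy‑3,4‑bis(methoxymethoxy)phenyl]propanal (not isolated) | O=CCCc1ccc(OCOC)c(OCOC)c1OC | intermediate
7 | 1‑(but‑3‑yn‑1‑yl)‑2‑methoxy‑3,4‑bis(methoxymethoxy)benzene | C#CCCc1ccc(OCOC)c(OCOC)c1OC | intermediate
8 | 4,4‑dichloro‑3‑{2‑[2‑methoxy‑3,4‑bis(methoxymethoxy)phenyl]ethyl}cyclobut‑2‑en‑1‑one | O=C1C=C(CCc2ccc(OCOC)c(OCOC)c2OC)C1(Cl)Cl | intermediate
9 | 3‑{2‑[2‑methoxy‑3,4‑bis(methoxymethoxy)phenyl]ethyl}cyclobut‑2‑en‑1‑one | O=C1C=C(CCc2ccc(OCOC)c(OCOC)c2OC)C1 | intermediate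
10 | chloroacetaldehyde dimethyl acetal (2‑chloro‑1,1‑dimethoxyethane) | COC(CCl)OC | starting material
11 | prenyl bromide (1‑bromo‑3‑methylbut‑2‑ene) | CC(C)=CCBr | starting material
12 | sodium methoxyacetylide (not isolated) | [Na+].[C-]#COC | intermediate
13 | 1‑methoxy‑5‑methylhex‑4‑en‑1‑yne | COC#CCC=C(C)C | intermediate
14 | 5‑[2‑methoxy‑3,4‑bis(methoxymethoxy)phenyl]‑3‑methylidenepent‑1‑en‑1‑one (vinylketene, not isolated) | O=C=CC(=C)CCc1ccc(OCOC)c(OCOC)c1OC | intermediate
15 | 3‑methoxy‑4‑{4‑[2‑methoxy‑3,4‑bis(methoxymethoxy)phenyl]but‑1‑en‑2‑yl}‑2‑(3‑methylbut‑2‑en‑1‑yl)cyclobut‑2‑en‑1‑one (racemic, not isolated) | O=C1C(CC=C(C)C)=C(OC)C1C(=C)CCc1ccc(OCOC)c(OCOC)c1OC | intermediate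
16 | (3E)‑3‑methoxy‑7‑[2‑methoxy‑3,4‑bis(methoxymethoxy)phenyl]‑2‑(3‑methylbut‑2‑en‑1‑yl)‑5‑methylidenehepta‑1,3‑dien‑1‑one (dienylketene, ketene carbon and vinyl group cis, not isolated) | O=C=C(CC=C(C)C)/C(OC)=C\C(=C)CCc1ccc(OCOC)c(OCOC)c1OC | intermediate
17 | 3‑methoxy‑5‑{2‑[2‑methoxy‑3,4‑bis(methoxymethoxy)phenyl]ethyl}‑2‑(3‑methylbut‑2‑en‑1‑yl)cyclohexa‑2,4‑dien‑1‑one (not isolated) | O=C1CC(CCc2ccc(OCOC)c(OCOC)c2OC)=CC(OC)=C1CC=C(C)C | intermediate
18 | 3‑methoxy‑5‑{2‑[2‑methoxy‑3,4‑bis(methoxymethoxy)phenyl]ethyl}‑2‑(3‑methylbut‑2‑en‑1‑yl)phenol | COc1cc(CCc2ccc(OCOC)c(OCOC)c2OC)cc(O)c1CC=C(C)C | intermediate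
19 | 1‑{2‑[3,5‑dimethoxy‑4‑(3‑methylbut‑2‑en‑1‑yl)phenyl]ethyl}‑2‑methoxy‑3,4‑bis(methoxymethoxy)benzene | COc1cc(CCc2ccc(OCOC)c(OCOC)c2OC)cc(OC)c1CC=C(C)C | intermediate
20 | 4‑{2‑[3,5‑dimethoxy‑4‑(3‑methylbut‑2‑en‑1‑yl)phenyl]ethyl}‑3‑methoxybenzene‑1,2‑diol | COc1cc(CCc2ccc(O)c(O)c2OC)cc(OC)c1CC=C(C)C | intermediate
21 | 4‑{2‑[3,5‑dimethoxy‑4‑(3‑methylbut‑2‑en‑1‑yl)phenyl]ethyl}‑2‑hydroxy‑3‑methoxyphenyl acetate | COc1cc(CCc2ccc(OC(C)=O)c(O)c2OC)cc(OC)c1CC=C(C)C | target

**Step count**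

Total: 12 steps. Longest linear sequence: 11 steps (steps 1–7 and 9–12); step 8 is a one-step side branch.

**Steps most likely to fail**

Step 12. The risk is poor discrimination between the two neighbouring catechol hydroxyls and acetyl transfer from one oxygen to the other once a monoacetate exists. The fallback sets out from 20 and comes back at 21. It tells the oxygens apart with a bulky silyl group instead of the small acyl group.
- TIPSCl and imidazole in DMF at 0 °C should silylate only the unhindered C4′ hydroxyl and give 3‑{2‑[3,5‑dimethoxy‑4‑(3‑methylbut‑2‑en‑1‑yl)phenyl]ethyl}‑2‑methoxy‑6‑{[tri(propan‑2‑yl)silyl]oxy}phenol F1.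
- MOMCl and i‑Pr2NEt in CH2Cl2 then cap the C3′ hydroxyl to give {4‑{2‑[3,5‑dimethoxy‑4‑(3‑methylbut‑2‑en‑1‑yl)phenyl]ethyl}‑3‑methoxy‑2‑(methoxymethoxy)phenoxy}tri(propan‑2‑yl)silane F2.
- Bu4NF in THF at 0 °C frees the C4′ oxygen as 4‑{2‑[3,5‑dimethoxy‑4‑(3‑methylbut‑2‑en‑1‑yl)phenyl]ethyl}‑3‑methoxy‑2‑(methoxymethoxy)phenol F3.
- Ac2O and pyridine give 4‑{2‑[3,5‑dimethoxy‑4‑(3‑methylbut‑2‑en‑1‑yl)phenyl]ethyl}‑3‑methoxy‑2‑(methoxymethoxy)phenyl acetate F4.
- ZnBr2 and n‑PrSH in CH2Cl2 at 0 °C remove the MOM group under aprotic, non-basic conditions, which should leave the aryl acetate and the prenyl group untouched and give little opportunity for acetyl migration; the product is 21.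

Step 6. The risk is loss of MOM groups, or acylation of the electron-rich ring B, caused by ZnCl2 and the acid chloride during ketene generation. The fallback sets out from 3 and comes back at 9. It avoids dichloroketene altogether.
- Methylenation of 3 with Ph3P=CH2 (Ph3PCH3Br, KOt‑Bu, THF) gives 1‑ethenyl‑2‑methoxy‑3,4‑bis(methoxymethoxy)benzene F5.
- Hydroboration with 9‑BBN and oxidative work-up (NaOH, H2O2) gives 2‑[2‑methoxy‑3,4‑bis(methoxymethoxy)phenyl]ethan‑1‑ol F6.
- I2, PPh3 and imidazole give 1‑(2‑iodoethyl)‑2‑methoxy‑3,4‑bis(methoxymethoxy)benzene F7.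
- Iodine–lithium exchange with t‑BuLi (2 equiv, Et2O, −78 °C) gives {2‑[2‑methoxy‑3,4‑bis(methoxymethoxy)phenyl]ethyl}lithium F8.
- F8 adds to the carbonyl group of 3‑ethoxycyclobut‑2‑en‑1‑one (a catalogue reagent, CCOC1=CC(=O)C1) to give 3‑ethoxy‑1‑{2‑[2‑methoxy‑3,4‑bis(methoxymethoxy)phenyl]ethyl}cyclobut‑2‑en‑1‑ol F9.
- Brief treatment with dilute aqueous HCl in THF at 0 °C hydrolyses the enol ether with allylic transposition and gives 9.

Step 8. The risk is base-induced isomerisation of the skipped enyne, together with ammonolysis of the allylic bromide or attack at its tertiary terminus, in liquid ammonia. The fallback sets out from 10 and comes back at 13. It makes the same C–C bond by copper-catalysed cross-coupling of a preformed alkynylmagnesium halide in THF, with no free amide and no ammonia present.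
- LiNEt2 (3 equiv) in THF (−78 → 0 °C) converts 10 into lithium methoxyacetylide F10.
- MgBr2·OEt2 transmetallates it to bromo(methoxyethynyl)magnesium F11.
- CuBr·SMe2 (5 mol %) and prenyl bromide 11 in THF at 0 °C give 13 by the standard copper-catalysed alkynyl–allyl coupling used for 1,4‑enynes.

**Further compounds**

F1 | step 12 | 3‑{2‑[3,5‑dimethoxy‑4‑(3‑methylbut‑2‑en‑1‑yl)phenyl]ethyl}‑2‑methoxy‑6‑{[tri(propan‑2‑yl)silyl]oxy}phenol | COc1cc(CCc2ccc(O[Si](C(C)C)(C(C)C)C(C)C)c(O)c2OC)cc(OC)c1CC=C(C)C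
F2 | step 12 | {4‑{2‑[3,5‑dimethoxy‑4‑(3‑methylbut‑2‑en‑1‑yl)phenyl]ethyl}‑3‑methoxy‑2‑(methoxymethoxy)phenoxy}tri(propan‑2‑yl)silane | COc1cc(CCc2ccc(O[Si](C(C)C)(C(C)C)C(C)C)c(OCOC)c2OC)cc(OC)c1CC=C(C)C
F3 | step 12 | 4‑{2‑[3,5‑dimethoxy‑4‑(3‑methylbut‑2‑en‑1‑yl)phenyl]ethyl}‑3‑methoxy‑2‑(methoxymethoxy)phenol | COc1cc(CCc2ccc(O)c(OCOC)c2OC)cc(OC)c1CC=C(C)C
F4 | step 12 | 4‑{2‑[3,5‑dimethoxy‑4‑(3‑methylbut‑2‑en‑1‑yl)phenyl]ethyl}‑3‑methoxy‑2‑(methoxymethoxy)phenyl acetate | COc1cc(CCc2ccc(OC(C)=O)c(OCOC)c2OC)cc(OC)c1CC=C(C)C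
F5 | step 6 | 1‑ethenyl‑2‑methoxy‑3,4‑bis(methoxymethoxy)benzene | C=Cc1ccc(OCOC)c(OCOC)c1OC
F6 | step 6 | 2‑[2‑methoxy‑3,4‑bis(methoxymethoxy)phenyl]ethan‑1‑ol | OCCc1ccc(OCOC)c(OCOC)c1OC
F7 | step 6 | 1‑(2‑iodoethyl)‑2‑methoxy‑3,4‑bis(methoxymethoxy)benzene | ICCc1ccc(OCOC)c(OCOC)c1OC
F8 | step 6 | {2‑[2‑methoxy‑3,4‑bis(methoxymethoxy)phenyl]ethyl}lithium | [Li]CCc1ccc(OCOC)c(OCOC)c1OC
F9 | step 6 | 3‑ethoxy‑1‑{2‑[2‑methoxy‑3,4‑bis(methoxymethoxy)phenyl]ethyl}cyclobut‑2‑en‑1‑ol | CCOC1=CC(O)(CCc2ccc(OCOC)c(OCOC)c2OC)C1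
F10 | step 8 | lithium methoxyacetylide | [Li+].[C-]#COC
F11 | step 8 | bromo(methoxyethynyl)magnesium | COC#C[Mg]Br
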